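(The earlier runs and the new flask are calculated for an exercise; noise was put on by code.)

Should the flask be charged as planned, with 0.99 mM impurity beside 2.0 mM free catalyst, or should we clean it first? That depends on whether the excess of right-handed substrate reaches 80% within 25 h, and how high it goes.

| flask | left-handed substrate | right-handed substrate | reagent | free catalyst | impurity | remark | time |
|---|---|---|---|---|---|---|---|
| summer | 0.20 M | 0.20 M | 0.30 M | 2 mM | 0.99 mM | run made earlier |  |
| autumn | 0.20 M | 0.20 M | 1.2 M | 2 mM | 0.99 mM | run made earlier |  |
| dusk | 0.20 M | 0.20 M | 0.60 M | 2 mM | 2 mM | run made earlier |  |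
| flask | 0.20 M | 0.20 M | 0.600 M | 2.0 mM | 0.99 mM |  | 25 h |

| run | time / h | right-handed substrate / % | left-handed substrate / % |
|---|---|---|---|
| summer | 2.00 | 49.2 | 21.6 |
| summer | 3.00 | 48.7 | 15.7 |
| summer | 5.00 | 49.3 | 11.2 |
| summer | 8.00 | 48.1 | 8.3 |
| summer | 10.0 | 47.9 | 5.5 |
| summer | 15.0 | 47.0 | 4.5 |
| summer | 25.0 | 47.2 | 2.3 |
| autumn | 2.00 | 47.2 | 3.4 |
| autumn | 3.00 | 46.9 | 0.7 |
| autumn | 5.00 | 46.5 | 1.1 |
| autumn | 8.00 | 44.6 | 0.5 |
| autumn | 10.0 | 44.5 | 0.1 |
| autumn | 15.0 | 43.6 | 0 |
| autumn | 25.0 | 41.6 | 0 |
| dusk | 5.00 | 49.3 | 35.5 |
| dusk | 10.0 | 49.2 | 35.7 |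
| dusk | 15.0 | 49.2 | 33.4 |
| dusk | 20.0 | 50.4 | 34.9 |
| dusk | 25.0 | 49.1 | 35.4 |

(standard deviation of a reading: 0.5 percentage points)

1. whether the excess of right-handed substrate over left-handed substrate among what is left of the two reaches 80% by 25 h (yes / no)
2. the highest excess of right-handed substrate over left-handed substrate among what is left of the two up to 25 h

- free catalyst is single-handed; left-handed substrate and right-handed substrate are mirror images of each other, charged as a racemate, each of them at the stated concentration

The dusk run, with 2 mM impurity, read 35.5% left-handed substrate at 5.00 h and 35.4% at 25.0 h, but the summer run, with the flask's impurity, went on down. How catalyst and reagent change need not concern us. We take each substrate's rate as proportional to its own c, with the same c of catalyst and reagent for both. Integrating, the logarithm of the fraction of c(left-handed substrate) left is then a constant multiple of that for c(right-handed substrate). This multiple is the selectivity factor, which the last summer reading gives as 53.4, a rough reading from a right-handed loss of 2.8 percentage points.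

At 80% excess, c(left-handed substrate)/c(right-handed substrate) is 0.111, so right-handed substrate keeps 95.9% of its charge. We should therefore watch for readings near 48.0% right-handed and 5.33% left-handed. That price says nothing of time, though, and the dusk run read an excess of 16.2% at 25.0 h. The summer run, with the flask's impurity and free catalyst but less reagent than the flask, read an excess of 90.7% at 25.0 h, above the wanted 80%, so we charge as planned. If right-handed substrate ends midway between the last summer and autumn readings, keeping 88.8%, our excess is 99.6%.

The forecast says yes and 98%, above which our figure stands, and expects that “it passes 80 % within a few hours”.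

The flask gives yes and 99.4%.

    reagent + free catalyst + left-handed substrate → free catalyst + left-handed product (k = 0.650 M⁻² s⁻¹)
    reagent + free catalyst + right-handed substrate → free catalyst + right-handed product (k = 0.0120 M⁻² s⁻¹)
    2 reagent → homo dimer (k = 1.10 × 10⁻⁴ M⁻¹ s⁻¹)
    free catalyst + impurity → spent catalyst (k = 4.20 M⁻¹ s⁻¹)

In the flask, impurity read 0% at 2.50 h, with free catalyst and spent catalyst at 50.5% and 49.5% of the catalyst charged. Free catalyst held that share while both catalysed steps ran, with half-lives of 0.74 h for left-handed and 40 h for right-handed substrate at 0.559 h, and homo dimer formed beside them until reagent read 5.93% at 25.0 h. The excess passed 80% at 3.17 h with right-handed substrate at 48.0%, where the factor 53.4 had put it at 48.0%. With doubled free catalyst and the other amounts as they are, the end excess is >99.9%.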